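A small charge of D is what ash holds in its first hours, while E and J stand at full strength, so the question in that flask is who gets E.

| setting | Wednesday's | Thursday's | Sunday's | Tuesday's | ash | alder | oak | larch |
|---|---|---|---|---|---|---|---|---|
| D | 0.30 M | 0.30 M | 0.30 M | 0.30 M | 0.30 M (fed, over 3.0 d) | 0.30 M | 0.30 M | 0.30 M |
| E | 1.2 equiv | 1.2 equiv | 1.2 equiv | 1.8 equiv | 1.20 equiv | 1.20 equiv (fed, over 3.0 d) | 1.20 equiv | 1.20 equiv (fed, over 20 h) |
| J | 5 equiv | 2.5 equiv | 10 equiv | 5 equiv | 5.00 equiv | 5.00 equiv | 5.00 equiv | 5.00 equiv |
| remark | run made earlier | run made earlier | run made earlier | run made earlier | all else is in the flask from the start; the feed brings no volume worth counting | all else is in the flask from the start; the feed brings no volume worth counting | everything together at the start | all else is in the flask from the start; the feed brings no volume worth counting |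
| time |  |  |  |  | 4.0 d | 4.0 d | 4.0 d | 4.0 d |

| run | time / d | G / % | X / % |
|---|---|---|---|
| Wednesday's | 0.208 | 0 | 14 |
| Wednesday's | 0.625 | 4 | 25 |
| Wednesday's | 1.04 | 6 | 22 |
| Wednesday's | 1.67 | 13 | 19 |
| Wednesday's | 2.50 | 18 | 16 |
| Wednesday's | 3.00 | 18 | 10 |
| Wednesday's | 4.00 | 20 | 5 |
| Thursday's | 0.167 | 3 | 13 |
| Thursday's | 0.500 | 3 | 29 |
| Thursday's | 0.833 | 5 | 29 |
| Thursday's | 1.25 | 14 | 31 |
| Thursday's | 2.08 | 19 | 28 |
| Thursday's | 2.50 | 22 | 24 |
| Thursday's | 3.00 | 26 | 16 |
| Sunday's | 0.250 | 0 | 14 |
| Sunday's | 0.417 | 2 | 16 |
| Sunday's | 0.625 | 2 | 15 |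
| Sunday's | 0.833 | 3 | 14 |
| Sunday's | 1.25 | 7 | 13 |
| Sunday's | 2.00 | 7 | 8 |
| Sunday's | 3.00 | 6 | 5 |
| Tuesday's | 0.625 | 7 | 33 |
| Tuesday's | 1.25 | 11 | 31 |
| Tuesday's | 2.08 | 18 | 20 |
| Tuesday's | 2.50 | 23 | 19 |
| Tuesday's | 3.00 | 31 | 16 |

(readings scatter by 2 percentage points)

- the analysis behind the earlier runs scatters by 2 percentage points, standard deviation

* the flask with the highest amount of G, in percent of the D charged ("all alike" if they lie within 1.5 percentage points) (ash / alder / oak / larch / all alike)
* final G, as a percentage of the D charged, in ash
* final G, as a percentage of the D charged, in alder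
* final G, as a percentage of the D charged, in oak
* final G, as a percentage of the D charged, in larch

Wednesday's run shows the contest. X and G together read 34.0 % at 2.50 d, so by that reading D caught about 28.3 % of the E dose. Sunday's, with more J, reads lower, at 20.0 % at 1.25 d, so I take the remaining E to go with J. I call the preference, the selectivity factor, the number of times more readily E takes an equivalent of D than an equivalent of J: 1.98 as read from Wednesday's. Sunday's reads 2.00 and Thursday's 1.61. In my reckoning, the share of E going to D at a given moment is the preference times the D present, divided by that same product plus the J present.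

Now I run ash slowly. Wednesday's early rise reads as an E lifetime of about 9.41 h. In ash, D comes in by the feed, so I count J as the competitor at first; its excess makes the loss of E pseudo-first-order, and taking D's part out of Wednesday's rate stretches that lifetime to about 13.1 h. This is shorter than the feed time, so in the middle I take the loss of E as the fast step: the average portion of E is spent one lifetime after the start, and by then the feed has brought in 0.182 of the charge, which I take as the D that E meets. That gives a share of 6.72 %, so X and G should total 8.07 %. By the end of the feed in ash, I reckon 0.415 % of the E remains. Scaling Wednesday's G of 20 % at 4.00 d by the product ratio gives ash 4.75 %. Oak has Wednesday's charges, so I take that reading for it. Alder and larch receive E late, so I place them between ash and oak.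

The forecast names oak, with 4 % for ash, below my figure, 16 % for alder, 21 % for oak and 19 % for larch, holding that “Feeding D wastes E before D arrives”.

The flask with the highest G is oak: ash gives 5.06 %, alder 8.33 %, oak 22.6 % and larch 16.6 %.

    D + E → X (k = 0.140 /M/h)
    J + E → Z (k = 0.0540 /M/h)
    D + J → Q (k = 0.0250 /M/h)
    X → G (k = 0.0150 /h)

My 4.75 % for ash stands against 5.06 %, and X and G in ash at 4.00 d total 7.76 % against my 8.07 %. A neighbour of ash charged with 3.00 equiv of E gets the same reckoning: with preference 1.98, the same lifetime and the same D met by E, I reckon it takes 6.72 % of a larger dose, or 20.2 % of X and G. That neighbour holds 10.6 % of X and 15.6 % of G at 4.00 d, together 26.2 %, more than reckoned, with J down to 37.0 % of its charge.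

The data come from a simulation with made-up constants.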